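# Proposed total synthesis of the humulane diester CNP0322023.1 by silicon-tethered transannular ring-closing metathesis

## The problem

The target is an eleven-membered carbocycle. Its ring atoms are numbered here C1 (angelate carbinol), C2, C3=C4 (E, methyl on C4), C5–C7, C8 (gem-dimethyl), C9 (acetate carbinol) and C10=C11 (Z, methyl on C11, C11 bonded to C1). Read from the SMILES, C1 is S and C9 is R.

A ring of this size is hard to close, both entropically and because of transannular strain. Its two trisubstituted double bonds must also come out with opposite, defined geometry.

The two stereocentres are 1,4-related across the C10=C11 bond and seven carbons apart the other way round. In an open chain neither can steer the other, so each must be set by an external chiral reagent or catalyst.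

The two oxygens carry different acyl groups. The only handle for telling the hydroxyls apart is steric: C9 is neopentylic next to C8, whereas C1 lies between a methylene and an sp2 carbon.

Three features are fragile:
- the angelate, which goes over to the tiglate under nucleophilic or acidic acyl activation;
- the free cis-2-ene-1,4-diol, which is doubly allylic and can ionise or cyclise in acid;
- any C1 carbonyl intermediate, which is β,γ-unsaturated and prone to conjugation.

The feature that opens the key step is the sequence O–C1–C11=C10–C9–O. One silicon atom closes these six atoms into a seven-membered 1,3,2-dioxasilepine, a ring that can hold only a cis double bond, which is the required Z geometry. In the (1S,9R) series the C1–C2 and C9–C8 bonds are trans on that ring, one pseudo-equatorial and one pseudo-axial.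

## Retrosynthesis

**Ester C–O bonds.** Target 28 is traced to hydroxy angelate 27 by removing the acetate, and 27 to diol 24 and angelic acid 25 through the mixed anhydride 26. The acetate is cut first because a small, cheap acyl donor can be forced onto the neopentylic C9 hydroxyl at the end. The isomerisation-prone angelate has to be transferred under mild, catalyst-free conditions, and these favour the less hindered C1 hydroxyl. Diol 24 carries no acyl or protecting groups. The forward steps must distinguish the two hydroxyls by steric bias alone and must not turn angelate into tiglate.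

**Si–O bonds of the bridge.** Diol 24 is derived from the silylene-bridged bicycle 23 by cleavage of both Si–O bonds. This adds atoms in the retrosynthetic sense, but it turns a Z alkene in an eleven-membered ring into an alkene in a seven-membered ring, where cis geometry is the only option. The forward step only has to free the cis-enediol without acid strong enough to ionise it.

**C10=C11 (key disconnection).** Retro-metathesis of 23 at C10=C11 gives the twelve-membered silylene 22, with a vinyl group on C9 and an isopropenyl group on C1.
- Against a cut at C3=C4: that alkene has no flanking heteroatoms for a tether, and no small ring can enforce its E geometry.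
- Against a σ-bond cut in the C5–C7 chain: it would need an activating group that must later be removed.
- In favour of C10=C11: it alone lies between both oxygens.
- Precursor 22 is monocyclic, has the same two stereocentres and needs no new one.
- The forward reaction must close transannularly within the twelve-membered ring, initiate at the hindered vinyl group and leave C3=C4 alone.

**Si–O bonds of the silaketal.** Silylene 22 is opened to the acyclic diol 19 and diisopropylsilyl bis(triflate) 20, with the mono-silylated triflate 21 as the stage between them. Assembling the silaketal from two separate alcohols and closing the large ring at carbon would bring back a carbon–carbon macrocyclisation. Closing at silicon needs only the diol. The forward step must make the second silylation intramolecular: the unhindered C1 hydroxyl reacts first in the cold, and the hindered C9 hydroxyl closes the ring under high dilution.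

**C1–C11 bond.** Diol 19 comes from its C9 silyl ether 18. Cutting C1–C11 in 18 gives the β,γ-unsaturated aldehyde 15 and a 2-propenyl nucleophile, supplied by Grignard reagent 16 through diisopropenylzinc 17 under a chiral amino-alcohol zinc catalyst.
- A cut at C1–C2 would need an allylmetal, which adds through its γ-terminus and gives the branched isomer.
- Reduction of an isopropenyl ketone would cost two more steps and pass through a conjugation-prone dienone.
- The precursor has lost the C1 stereocentre and three carbons.
- The forward step needs Re-face selectivity from the catalyst and no migration of C3=C4.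

**C2–C3 and C4–CH3 bonds.** Aldehyde 15 comes from homoallylic alcohol 14. That alcohol is cut to terminal alkyne 10 and ethylene oxide 11 by way of alkenylalane 12 and its alanate 13. Methylmetalation of an alkyne fixes the E geometry through its syn mechanism, whereas carbonyl olefination at a trisubstituted position gives isomer mixtures. The precursor has no alkene geometry to control. The forward step must be regioselective, keep configuration at the alkenyl carbon and tolerate the vinyl group and the silyl ether.

**C9–C10 bond.** Alkyne 10 is the silyl ether of alcohol 9. Cutting C9–C10 gives aldehyde 6 and a vinyl nucleophile from vinylmagnesium bromide 7 via divinylzinc 8, with the same catalyst and the same face as at C1.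
- This addition must precede the methylalumination, which an aldehyde would not survive.
- The neopentylic aldehyde cannot enolise, which makes it a good substrate for the addition.
- Alkynylation followed by semi-reduction would cost extra steps and clash with the terminal alkyne already present.

**C7–C8 bond.** Aldehyde 6 comes from nitrile 4 through aldimine 5, and 4 from isobutyronitrile 1 and 5-iodopent-1-yne 2 through the lithiated nitrile 3. Alkylation builds the quaternary carbon directly from two commercial pieces. A nitrile is chosen over an ester because one hydride step then gives the aldehyde.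

## Roads not taken

**Alternative 1:** sulfone carbanion ring closure at C5–C6.
- **Cut and key step:** the C5–C6 σ-bond is cut. LiN(SiMe3)2 at high dilution would deprotonate C6 of the open-chain bromo sulfone A1, and the carbanion would displace the allylic bromide at C5 to give the eleven-membered sulfone A2.
- **Merits:** this type of closure is well established for ten- to fourteen-membered terpenoid rings. It is an SN2 reaction at a primary allylic carbon. The two oxygens carry different silyl groups from the start, so their differentiation is certain.
- **Weak points:** the Z C10=C11 alkene still needs its own stereoselective construction in the open chain. Dimerisation and SN2' attack at C3 compete with closure. The sulfonyl group must be put in and then removed reductively from A2.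
- **Comparison:** Alternative 1 is better in the precedent for its ring closure and in hydroxyl differentiation. The chosen plan sets against this that one step delivers both the ring and the Z geometry, that no activating group is added or removed, and that the sequence is markedly shorter. It accepts a late, sterically controlled acylation, for which a fallback exists.

**Alternative 2:** Grob fragmentation of a fused six-seven bicycle.
- **Cut and key step:** the eleven-membered ring is traced to the bicycle A3, with C4–C9 as the ring-fusion bond, a tertiary hydroxyl on C9 and a mesylate on C3. KOtBu would form the C9 alkoxide, which fragments with cleavage of C4–C9 and loss of mesylate to give the dienone A4 with the E C3=C4 bond.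
- **Merits:** no medium ring is closed, since it emerges from two common rings. The anti-periplanar mechanism transfers the C3/C4 relative configuration stereospecifically into E geometry. No high dilution is needed.
- **Weak points:** A3 contains three contiguous fully substituted carbons (C4, C9, C8) and four stereocentres, three of which are destroyed in the fragmentation. In A4 the C9 carbinol is a ketone, so its configuration would have to be created late, by reduction of a Z-enone in a flexible ring with only the remote C1 centre as guide.
- **Comparison:** for forming the ring and the E alkene this route is probably more dependable than the chosen key step. The chosen plan sets against it that both carbinols are fixed early by catalyst control on simple acyclic aldehydes, that no ring ketone is ever reduced, and that no congested bicycle has to be built.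

**Alternative 3:** Ramberg–Bäcklund contraction of a twelve-membered thiacycle.
- **Cut and key step:** the C6–C7 bond is cut and a sulfonyl group inserted, which gives the cyclic α-chloro sulfone A5. KOtBu would generate the C7 carbanion, which attacks the chlorinated C6; the episulfone loses SO2 and the ring contracts to the triene A6 with an additional C6=C7 alkene.
- **Merits:** closing a twelve-membered ring through carbon–sulfur bond formation is forgiving. The contraction is intramolecular and well known. The hydroxyls are again differentiated by their silyl groups.
- **Weak points:** C7 is neopentylic, so bond formation to sulfur next to C8 is slow. Oxidation at sulfur must spare two electron-rich trisubstituted alkenes. The extra C6=C7 bond in A6 must be hydrogenated selectively beside C3=C4, C10=C11 and two allylic C–O bonds. The Z alkene must still be made beforehand.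
- **Comparison:** the ring-forming events have better precedent than a bridged metathesis. The chosen plan sets against this that it spends no steps on a bond that carries no function in the target. Its only auxiliary is the silicon tether, which also protects both hydroxyls and leaves in a single fluoride step.

Key step: step 10

**Remarks on the chemistry.**
- The sense of induction of (+)-3-exo-morpholinoisoborneol [(+)-MIB] is assumed by analogy with dialkylzinc additions, where its mirror image directs attack to the Si face. The configurations of 9 and 18 should be confirmed by Mosher ester analysis, and the antipodal ligand used if the sense proves opposite.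
- Zinc reagents 8 and 17 are generated in the flask from the commercial Grignard reagents and freed of magnesium halide before the aldehyde is added.

## Route

Step 1
Reactants: 1 isobutyronitrile; 2 5-iodopent-1-yne
Product: 4 2,2-dimethylhept-6-ynenitrile, via lithiated isobutyronitrile 3 (not isolated)
Conditions: LiN(iPr)2, THF, −78 °C; then 2, −78 °C → rt
Reagents that add atoms: none
Why: α-Alkylation of a nitrile-stabilised tertiary carbanion with a primary iodide (SN2) forms C7–C8 and the quaternary C8; substitution at the unhindered iodide should outrun proton transfer from the alkyne C–H, and the product has no α-hydrogen left.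

Step 2
Reactants: 4 2,2-dimethylhept-6-ynenitrile
Product: 6 2,2-dimethylhept-6-ynal, via N-(diisobutylalumanyl)aldimine 5 (not isolated)
Conditions: iBu2AlH, CH2Cl2, −78 °C; then aq. tartaric acid, 0 °C
Reagents that add atoms: water, SMILES O
Why: Partial reduction of a nitrile with iBu2AlH stops at the N-aluminated aldimine, which is hydrolysed to the aldehyde on work-up; the terminal alkyne is not hydroaluminated at −78 °C.

Step 3
Reactants: 6 2,2-dimethylhept-6-ynal; 7 vinylmagnesium bromide
Product: 9 (3R)-4,4-dimethylnon-1-en-8-yn-3-ol, via divinylzinc 8 (not isolated)
Conditions: 7, ZnCl2, Et2O, 0 °C; 1,4-dioxane, filter off MgBrCl(dioxane); then (+)-MIB (5 mol%), 6, toluene, −20 → 0 °C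
Reagents that add atoms: none
Why: Amino-alcohol-catalysed enantioselective addition of an alkenylzinc reagent to an aldehyde; the zinc alkoxide of (+)-MIB should deliver the vinyl group to the Re face of the non-enolisable neopentylic aldehyde, which sets C9 as R. Vinyl transfer to the aldehyde is expected to be much faster than zincation of the alkyne C–H at this temperature.

Step 4
Reactants: 9 (3R)-4,4-dimethylnon-1-en-8-yn-3-ol
Product: 10 tert-butyl{[(3R)-4,4-dimethylnon-1-en-8-yn-3-yl]oxy}dimethylsilane
Conditions: TBSOTf, 2,6-lutidine, CH2Cl2, −78 → 0 °C
Reagents that add atoms: tert-butyldimethylsilyl trifluoromethanesulfonate, SMILES CC(C)(C)[Si](C)(C)OS(=O)(=O)C(F)(F)F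
Why: Silyl triflate with a hindered pyridine base is the standard silylation of a hindered secondary alcohol; the TBS ether keeps the C9 oxygen out of the alane, alkyllithium, oxidation and second organozinc steps.

Step 5
Reactants: 10 tert-butyl{[(3R)-4,4-dimethylnon-1-en-8-yn-3-yl]oxy}dimethylsilane; 11 ethylene oxide
Product: 14 (3E,9R)-9-[(tert-butyldimethylsilyl)oxy]-4,8,8-trimethylundeca-3,10-dien-1-ol, via alkenyldimethylalane 12 (not isolated), via lithium alkenylalanate 13 (not isolated)
Conditions: AlMe3, Cp2ZrCl2 (cat.), CH2Cl2, 0 °C → rt; evaporate, hexane; n-BuLi, THF, −78 °C; then 11, −78 → 0 °C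
Reagents that add atoms: trimethylaluminium, SMILES C[Al](C)C
Why: Zirconium-catalysed methylalumination of a terminal alkyne is a syn addition that places methyl on the internal carbon and aluminium on the terminus; the butyl alanate then opens ethylene oxide with retention at the alkenyl carbon, so the C4 methyl, C2 and C1 are added and C3=C4 is formed E in one flask. The neopentylic monosubstituted alkene reacts far more slowly than the alkyne under these conditions.

Step 6
Reactants: 14 (3E,9R)-9-[(tert-butyldimethylsilyl)oxy]-4,8,8-trimethylundeca-3,10-dien-1-ol
Product: 15 (3E,9R)-9-[(tert-butyldimethylsilyl)oxy]-4,8,8-trimethylundeca-3,10-dienal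
Conditions: Dess–Martin periodinane, NaHCO3, CH2Cl2, 0 °C; used at once
Reagents that add atoms: none
Why: Buffered Dess–Martin oxidation converts homoallylic primary alcohols into β,γ-unsaturated aldehydes without moving the double bond into conjugation; the crude aldehyde is carried forward directly to avoid isomerisation on storage.

Step 7
Reactants: 15 (3E,9R)-9-[(tert-butyldimethylsilyl)oxy]-4,8,8-trimethylundeca-3,10-dienal; 16 isopropenylmagnesium bromide
Product: 18 (3S,5E,11R)-11-[(tert-butyldimethylsilyl)oxy]-2,6,10,10-tetramethyltrideca-1,5,12-trien-3-ol, via diisopropenylzinc 17 (not isolated)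
Conditions: 16, ZnCl2, Et2O, 0 °C; 1,4-dioxane, filter off MgBrCl(dioxane); then (+)-MIB (10 mol%), 15, toluene, −20 → 0 °C
Reagents that add atoms: none
Why: The same amino-alcohol-catalysed alkenylzinc addition; Re-face delivery of the 2-propenyl group should set C1 as S under catalyst control, independent of the remote C9 centre, and the weakly basic medium should leave the β,γ double bond in place. Any stereoisomer arising from incomplete control at either centre is a diastereomer from this point on and can be removed at a later stage.

Step 8
Reactants: 18 (3S,5E,11R)-11-[(tert-butyldimethylsilyl)oxy]-2,6,10,10-tetramethyltrideca-1,5,12-trien-3-ol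
Product: 19 (3S,5E,11R)-2,6,10,10-tetramethyltrideca-1,5,12-triene-3,11-diol
Conditions: Bu4NF, THF, rt → 45 °C
Reagents that add atoms: none
Why: Fluoride cleavage of the TBS ether; the triene diol has no base-sensitive function.

Step 9
Reactants: 19 (3S,5E,11R)-2,6,10,10-tetramethyltrideca-1,5,12-triene-3,11-diol; 20 diisopropylsilyl bis(trifluoromethanesulfonate)
Product: 22 (4S,6E,12R)-12-ethenyl-7,11,11-trimethyl-2,2-di(propan-2-yl)-4-(prop-1-en-2-yl)-1,3-dioxa-2-silacyclododec-6-ene, via C1-O-silyl triflate 21 (not isolated)
Conditions: 20 (1.05 equiv), 2,6-lutidine, CH2Cl2 (about 2 mM), slow addition of 19 at −78 °C; then → rt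
Reagents that add atoms: none
Why: Dialkylsilylene formation from a diol and a silyl bis(triflate); the unhindered C1 hydroxyl is silylated first in the cold, and on warming under high dilution the only nucleophile left, the neopentylic C9 hydroxyl, closes the twelve-membered ring on the remaining Si–OTf bond. A silyl triflate is reactive enough for hindered alcohols, and the diisopropyl silaketal should survive chromatography.

Step 10
Reactants: 22 (4S,6E,12R)-12-ethenyl-7,11,11-trimethyl-2,2-di(propan-2-yl)-4-(prop-1-en-2-yl)-1,3-dioxa-2-silacyclododec-6-ene
Product: 23 (1S,3E,9R,13Z)-4,8,8,13-tetramethyl-11,11-di(propan-2-yl)-10,12-dioxa-11-silabicyclo[7.3.2]tetradeca-3,13-diene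
Conditions: second-generation Grubbs catalyst (H2IMes)(PCy3)Cl2Ru=CHPh (in portions), 1,4-benzoquinone (cat.), toluene (about 1 mM), 80–110 °C, argon sparge
Reagents that add atoms: none
Why: The ruthenium benzylidene should initiate at the only monosubstituted alkene, the C9 vinyl group; the C10 alkylidene then meets the isopropenyl group held across the O–Si–O unit, and [2+2] cycloaddition with C10 bonding to C11 followed by cycloreversion forms C10=C11 and releases a methylidene that leaves as ethene. The closest known reaction type is the temporary-silicon-tethered ring-closing metathesis of acyclic bis(allyloxy)dialkylsilanes to 4,7-dihydro-1,3,2-dioxasilepines, which accepts a 1,1-disubstituted partner; the same closure across a macrocyclic silaketal, where it is transannular and leaves a bridged bicycle, is an extension that still has to be shown. The dioxasilepine closes as an ordinary seven-membered ring-closing metathesis between two allylic termini, and the same bond closes the eleven-membered carbocycle as a transannular contraction of the twelve-membered ring, so no separate macrocyclisation is required. No stereocentre is created; the new double bond must be Z because it is endocyclic in a seven-membered ring, and the untouched C1 and C9 centres place their ring-carbon bonds trans on the dioxasilepine, one pseudo-equatorial and one pseudo-axial. The step needs ring closure to beat intermolecular metathesis, which millimolar dilution and the pre-formed tether should secure. It also needs C3=C4 to stay out: as a trisubstituted internal alkene it should react far more slowly than the isopropenyl group, and its engagement would have to expel a disubstituted alkylidene or form an eight-membered siloxacycle. Removal of ethene drives the reaction forward, and 1,4-benzoquinone suppresses hydride-mediated isomerisation of the allylic silyl ethers.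

Step 11
Reactants: 23 (1S,3E,9R,13Z)-4,8,8,13-tetramethyl-11,11-di(propan-2-yl)-10,12-dioxa-11-silabicyclo[7.3.2]tetradeca-3,13-diene
Product: 24 (1R,2Z,4S,6E)-3,7,11,11-tetramethylcycloundeca-2,6-diene-1,4-diol
Conditions: HF·pyridine, excess pyridine, THF, 0 °C → rt
Reagents that add atoms: none
Why: Fluoride cleaves both Si–O bonds of the dialkylsilylene; buffering with pyridine keeps the medium from ionising the doubly allylic cis-enediol.

Step 12
Reactants: 24 (1R,2Z,4S,6E)-3,7,11,11-tetramethylcycloundeca-2,6-diene-1,4-diol; 25 angelic acid [(2Z)-2-methylbut-2-enoic acid]
Product: 27 (1S,2Z,4R,9E)-4-hydroxy-2,5,5,9-tetramethylcycloundeca-2,9-dien-1-yl (2Z)-2-methylbut-2-enoate, via angelic 2,4,6-trichlorobenzoic anhydride 26 (not isolated)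
Conditions: 25, 2,4,6-trichlorobenzoyl chloride, Et3N, toluene, rt; then 24, 60–75 °C (no DMAP)
Reagents that add atoms: none
Why: Yamaguchi-type esterification through the mixed anhydride; without a nucleophilic catalyst the angeloyl group should be transferred without isomerising to tigloyl, and the C1 hydroxyl, flanked by a methylene and an sp2 carbon, should react well ahead of the neopentylic C9 hydroxyl.

Step 13
Reactants: 27 (1S,2Z,4R,9E)-4-hydroxy-2,5,5,9-tetramethylcycloundeca-2,9-dien-1-yl (2Z)-2-methylbut-2-enoate
Product: 28 (1S,2Z,4R,9E)-4-acetoxy-2,5,5,9-tetramethylcycloundeca-2,9-dien-1-yl (2Z)-2-methylbut-2-enoate (target)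
Conditions: Ac2O, DMAP, Et3N, CH2Cl2, rt
Reagents that add atoms: acetic anhydride, SMILES CC(=O)OC(C)=O
Why: DMAP-catalysed acetylation of the remaining hindered secondary alcohol; a formed angelate ester should not isomerise under these conditions, because isomerisation belongs to the activated acyl stage, not to the ester.

## Compound list

1 | isobutyronitrile (2-methylpropanenitrile) | CC(C)C#N | starting material
2 | 5-iodopent-1-yne | C#CCCCI | starting material
3 | lithiated isobutyronitrile (2-lithio-2-methylpropanenitrile) | CC(C)([Li])C#N | intermediate
4 | 2,2-dimethylhept-6-ynenitrile | C#CCCCC(C)(C)C#N | intermediate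
5 | N-(diisobutylalumanyl)-2,2-dimethylhept-6-yn-1-imine | C#CCCCC(C)(C)C=N[Al](CC(C)C)CC(C)C | intermediate
6 | 2,2-dimethylhept-6-ynal | C#CCCCC(C)(C)C=O | intermediate
7 | vinylmagnesium bromide | C=C[Mg]Br | starting material
8 | divinylzinc | C=C[Zn]C=C | intermediate
9 | (3R)-4,4-dimethylnon-1-en-8-yn-3-ol | C#CCCCC(C)(C)[C@@H](C=C)O | intermediate
10 | tert-butyl{[(3R)-4,4-dimethylnon-1-en-8-yn-3-yl]oxy}dimethylsilane | C#CCCCC(C)(C)[C@@H](C=C)O[Si](C)(C)C(C)(C)C | intermediate
11 | ethylene oxide (oxirane) | C1CO1 | starting material
12 | {(1E,7R)-7-[(tert-butyldimethylsilyl)oxy]-2,6,6-trimethylnona-1,8-dien-1-yl}dimethylalumane | C[Al](C)/C=C(\C)CCCC(C)(C)[C@@H](C=C)O[Si](C)(C)C(C)(C)C | intermediate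
13 | lithium butyl{(1E,7R)-7-[(tert-butyldimethylsilyl)oxy]-2,6,6-trimethylnona-1,8-dien-1-yl}dimethylaluminate | [Li+].CCCC[Al-](C)(C)/C=C(\C)CCCC(C)(C)[C@@H](C=C)O[Si](C)(C)C(C)(C)C | intermediate
14 | (3E,9R)-9-[(tert-butyldimethylsilyl)oxy]-4,8,8-trimethylundeca-3,10-dien-1-ol | OCC/C=C(\C)CCCC(C)(C)[C@@H](C=C)O[Si](C)(C)C(C)(C)C | intermediate
15 | (3E,9R)-9-[(tert-butyldimethylsilyl)oxy]-4,8,8-trimethylundeca-3,10-dienal | O=CC/C=C(\C)CCCC(C)(C)[C@@H](C=C)O[Si](C)(C)C(C)(C)C | intermediate
16 | isopropenylmagnesium bromide (prop-1-en-2-ylmagnesium bromide) | C=C(C)[Mg]Br | starting material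
17 | diisopropenylzinc [di(prop-1-en-2-yl)zinc] | C=C(C)[Zn]C(C)=C | intermediate
18 | (3S,5E,11R)-11-[(tert-butyldimethylsilyl)oxy]-2,6,10,10-tetramethyltrideca-1,5,12-trien-3-ol | C=C(C)[C@@H](O)C/C=C(\C)CCCC(C)(C)[C@@H](C=C)O[Si](C)(C)C(C)(C)C | intermediate
19 | (3S,5E,11R)-2,6,10,10-tetramethyltrideca-1,5,12-triene-3,11-diol | C=C(C)[C@@H](O)C/C=C(\C)CCCC(C)(C)[C@@H](C=C)O | intermediate
20 | diisopropylsilyl bis(trifluoromethanesulfonate) | CC(C)[Si](OS(=O)(=O)C(F)(F)F)(OS(=O)(=O)C(F)(F)F)C(C)C | starting material
21 | {[(3S,5E,11R)-11-hydroxy-2,6,10,10-tetramethyltrideca-1,5,12-trien-3-yl]oxy}di(propan-2-yl)silyl trifluoromethanesulfonate | C=C(C)[C@@H](O[Si](OS(=O)(=O)C(F)(F)F)(C(C)C)C(C)C)C/C=C(\C)CCCC(C)(C)[C@@H](C=C)O | intermediate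
22 | (4S,6E,12R)-12-ethenyl-7,11,11-trimethyl-2,2-di(propan-2-yl)-4-(prop-1-en-2-yl)-1,3-dioxa-2-silacyclododec-6-ene | CC(C)[Si]1(C(C)C)O[C@H](C(C)=C)C/C=C(\C)CCCC(C)(C)[C@@H](C=C)O1 | intermediate
23 | (1S,3E,9R,13Z)-4,8,8,13-tetramethyl-11,11-di(propan-2-yl)-10,12-dioxa-11-silabicyclo[7.3.2]tetradeca-3,13-diene | CC(C)[Si]2(C(C)C)O[C@H]1C/C=C(\C)CCCC(C)(C)[C@H](O2)/C=C\1C | intermediate
24 | (1R,2Z,4S,6E)-3,7,11,11-tetramethylcycloundeca-2,6-diene-1,4-diol | O[C@H]1C/C=C(\C)CCCC(C)(C)[C@H](O)/C=C\1C | intermediate
25 | angelic acid [(2Z)-2-methylbut-2-enoic acid] | C/C=C(/C)C(=O)O | starting material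
26 | (2Z)-2-methylbut-2-enoic 2,4,6-trichlorobenzoic anhydride | C/C=C(/C)C(=O)OC(=O)c1c(Cl)cc(Cl)cc1Cl | intermediate
27 | (1S,2Z,4R,9E)-4-hydroxy-2,5,5,9-tetramethylcycloundeca-2,9-dien-1-yl (2Z)-2-methylbut-2-enoate | C/C=C(/C)C(=O)O[C@H]1C/C=C(\C)CCCC(C)(C)[C@H](O)/C=C\1C | intermediate
28 | (1S,2Z,4R,9E)-4-acetoxy-2,5,5,9-tetramethylcycloundeca-2,9-dien-1-yl (2Z)-2-methylbut-2-enoate | C/C=C(/C)C(=O)O[C@H]1C/C=C(\C)CCCC(C)(C)[C@H](OC(C)=O)/C=C\1C | target

## Step count and least certain steps

Total step count: 13. Longest linear sequence: 13 steps, from 1 and 2 to 28. Compounds 7, 11, 16, 20 and 25 enter as commercial materials.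

**Step 10 (key step).**
- Most likely failure: the alkylidene formed at the hindered C9 vinyl group finds no low-strain path to the isopropenyl group across the trans-bridged framework. Intermolecular metathesis to dimers and oligomers, or ring-opening engagement of C3=C4, would then take over. Slow initiation next to the quaternary C8 would aggravate this.
- Fallback: this gives up the tether and uses conventional macrocyclic metathesis. It sets out from diol 19, which is silylated with Et3SiCl and imidazole to the bis(triethylsilyl) ether F1. Ring-closing metathesis of F1 with the same ruthenium catalyst under high dilution would give the cycloundecadiene bis(triethylsilyl) ether F2. The Z isomer is separated from any E isomer and desilylated with HF·pyridine, which returns to the route at 24.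
- Cost: the Z geometry is no longer enforced, so the fallback stands or falls with the isomer distribution.

**Step 9.**
- Most likely failure: intermolecular silylation. A second diol molecule may attack the mono-silylated triflate faster than the hindered C9 hydroxyl closes the twelve-membered ring, which gives dimeric silaketals.
- Fallback: this separates the two Si–O bond formations by using a silicon hydride as a latent leaving group. It sets out from diol 19, which is silylated at the C1 hydroxyl with iPr2SiHCl and imidazole at −78 °C to the hydrosilyl ether F3. N-Bromosuccinimide converts the Si–H bond into Si–Br to give the bromosilyl ether F4. F4 is added slowly to Et3N and DMAP in CH2Cl2 at high dilution, so that the only reactive pair in the molecule closes the ring. This returns to the route at 22.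

**Step 7.**
- Most likely failure: eroded facial selectivity with an unbranched aldehyde, or migration of the β,γ double bond into conjugation before addition.
- Fallback: this replaces catalytic addition by reduction of a ketone. It sets out from aldehyde 15, which is treated with Grignard reagent 16 at −78 °C to give the C1-epimeric alcohols F5. Dess–Martin oxidation gives the isopropenyl ketone F6. CBS reduction with the (R)-oxazaborolidine and catecholborane at −78 °C, in which the α-methylvinyl group acts as the large substituent, should give the S carbinol and return to the route at 18.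

**Step 12.**
- Most likely failure: incomplete site selectivity, with acylation at C9 or at both hydroxyls, or partial isomerisation to the tiglate on prolonged heating.
- Fallback: this differentiates the hydroxyls by silylation and reverses the order of acylation. It sets out from diol 24, which is silylated at the less hindered hydroxyl with Et3SiCl and imidazole at −40 °C to the C1 triethylsilyl ether F7. Acetylation with Ac2O and DMAP gives the silyl ether acetate F8, and HF·pyridine frees the C1 hydroxyl to give the hydroxy acetate F9. Esterification of F9 with the mixed anhydride 26 returns to the route at 28.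

## Further compounds

F1 | step 10 | (3S,5E,11R)-2,6,10,10-tetramethyl-3,11-bis[(triethylsilyl)oxy]trideca-1,5,12-triene | C=C(C)[C@@H](O[Si](CC)(CC)CC)C/C=C(\C)CCCC(C)(C)[C@@H](C=C)O[Si](CC)(CC)CC
F2 | step 10 | (1R,2Z,4S,6E)-3,7,11,11-tetramethyl-1,4-bis[(triethylsilyl)oxy]cycloundeca-2,6-diene | CC[Si](CC)(CC)O[C@H]1C/C=C(\C)CCCC(C)(C)[C@H](O[Si](CC)(CC)CC)/C=C\1C
F3 | step 9 | (3S,5E,11R)-3-{[di(propan-2-yl)silyl]oxy}-2,6,10,10-tetramethyltrideca-1,5,12-trien-11-ol | C=C(C)[C@@H](O[SiH](C(C)C)C(C)C)C/C=C(\C)CCCC(C)(C)[C@@H](C=C)O
F4 | step 9 | (3S,5E,11R)-3-{[bromodi(propan-2-yl)silyl]oxy}-2,6,10,10-tetramethyltrideca-1,5,12-trien-11-ol | C=C(C)[C@@H](O[Si](Br)(C(C)C)C(C)C)C/C=C(\C)CCCC(C)(C)[C@@H](C=C)O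
F5 | step 7 | (5E,11R)-11-[(tert-butyldimethylsilyl)oxy]-2,6,10,10-tetramethyltrideca-1,5,12-trien-3-ol, both C3 epimers | C=C(C)C(O)C/C=C(\C)CCCC(C)(C)[C@@H](C=C)O[Si](C)(C)C(C)(C)C
F6 | step 7 | (5E,11R)-11-[(tert-butyldimethylsilyl)oxy]-2,6,10,10-tetramethyltrideca-1,5,12-trien-3-one | C=C(C)C(=O)C/C=C(\C)CCCC(C)(C)[C@@H](C=C)O[Si](C)(C)C(C)(C)C
F7 | step 12 | (1R,2Z,4S,6E)-3,7,11,11-tetramethyl-4-[(triethylsilyl)oxy]cycloundeca-2,6-dien-1-ol | CC[Si](CC)(CC)O[C@H]1C/C=C(\C)CCCC(C)(C)[C@H](O)/C=C\1C
F8 | step 12 | (1R,2Z,4S,6E)-3,7,11,11-tetramethyl-4-[(triethylsilyl)oxy]cycloundeca-2,6-dien-1-yl acetate | CC[Si](CC)(CC)O[C@H]1C/C=C(\C)CCCC(C)(C)[C@H](OC(C)=O)/C=C\1C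
F9 | step 12 | (1R,2Z,4S,6E)-4-hydroxy-3,7,11,11-tetramethylcycloundeca-2,6-dien-1-yl acetate | O[C@H]1C/C=C(\C)CCCC(C)(C)[C@H](OC(C)=O)/C=C\1C
A1 | alternative 1 | open-chain precursor with C5 allylic bromide and C6 phenyl sulfone, C1 triethylsilyl ether and C9 tert-butyldimethylsilyl ether | BrC/C(C)=C/C[C@H](O[Si](CC)(CC)CC)/C(C)=C\[C@@H](O[Si](C)(C)C(C)(C)C)C(C)(C)CCS(=O)(=O)c1ccccc1
A2 | alternative 1 | eleven-membered diene carrying the C6 phenylsulfonyl group, C1 triethylsilyl ether and C9 tert-butyldimethylsilyl ether | CC[Si](CC)(CC)O[C@H]1C/C=C(\C)CC(S(=O)(=O)c2ccccc2)CC(C)(C)[C@H](O[Si](C)(C)C(C)(C)C)/C=C\1C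
A3 | alternative 2 | fused six-seven bicycle with C9 tertiary hydroxyl, C3 mesylate and C1 tert-butyldimethylsilyl ether (one diastereomer set up for anti fragmentation) | CC(C)(C)[Si](C)(C)O[C@H]1C[C@@H](OS(C)(=O)=O)[C@]2(C)CCCC(C)(C)[C@@]2(O)/C=C\1C
A4 | alternative 2 | eleven-membered C9 dienone with C1 tert-butyldimethylsilyl ether | CC(C)(C)[Si](C)(C)O[C@H]1C/C=C(\C)CCCC(C)(C)C(=O)/C=C\1C
A5 | alternative 3 | twelve-membered cyclic sulfone chlorinated at C6 (either C6 epimer), C1 triethylsilyl ether and C9 tert-butyldimethylsilyl ether | CC[Si](CC)(CC)O[C@H]1C/C=C(\C)CC(Cl)S(=O)(=O)CC(C)(C)[C@H](O[Si](C)(C)C(C)(C)C)/C=C\1C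
A6 | alternative 3 | eleven-membered triene bis-silyl ether with additional C6=C7 alkene | CC[Si](CC)(CC)O[C@H]1C/C=C(\C)CC=CC(C)(C)[C@H](O[Si](C)(C)C(C)(C)C)/C=C\1C
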